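## The problem

Numbering used throughout (daucane numbering; daucane = 4-isopropyl-1,8-dimethylbicyclo[5.3.0]decane): C1 ring-fusion carbon with methyl, C2 ketone, C3 CH2, C4 CH(isopropyl), C5 ring-fusion carbinol, C6 and C7 CH2, C8 olefinic C(methyl), C9 olefinic CH, C10 CH(O-acyl). Ring A is the cyclopentanone (C1–C5), ring B the cycloheptene (C1, C5–C10).

Target 20 is a cis-fused bicyclo[5.3.0]decane whose two rings share the C1–C5 bond. It has four contiguous stereocentres (C4, C5, C1, C10), read from the SMILES as 1R,4R,5S,10R: the C1 methyl, C5 hydroxyl and C4 isopropyl groups lie on one face and the C10 ester on the other. The hard bond is C1–C5: it joins an all-carbon quaternary centre to a tertiary carbinol, and C1 is flanked by three oxygenated carbons (C2, C5, C10). The C8=C9 double bond must sit exactly between the methyl-bearing C8 and C9, allylic to C10. C4 is the only stereocentre that can be set early by catalysis; it can direct C5 and C1 if the ring fusion is formed in a ring closure whose tether contains it, and the C5 hydroxyl can then direct hydride to C10. The C5 hydroxyl is β to the C2 ketone through the non-enolisable C1, so a free C5 alkoxide invites retro-aldol cleavage of C1–C5; the ester is allylic and 1,3 to a hydroxyl (acyl migration). Ketone and free carbinol should therefore meet only at the end, in neutral media.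

The feature the plan uses: in ring B the carbinol carbon C5 and the methyl-bearing olefinic carbon C8 stand 1,4 to each other (C5–C6–C7–C8), and the remaining three ring atoms C9–C10–C1 carry oxygen on the middle one. An ether bridge C5–O–C8 therefore turns ring B into the (4+3) adduct of a 2-methyl-5-alkylfuran (O, C5, C6, C7, C8) and an oxyallyl cation (C9–C10(O)–C1). The C10 ketone left by that cycloaddition is placed to expel the bridge oxygen from C8 and create C8=C9.

## Retrosynthesis

**20 ⇒ 19 ⇒ 18 ⇒ 16 + 17 (oxidation level and ester).** No C–C bond is cut. The C2 ketone is written back to a carbinol (19), carried as its triethylsilyl ether (18), and the ester to diol 16 and 4-methoxybenzoyl chloride 17. With C2 at the alcohol level the molecule has a single carbonyl in all later steps: no competition in the reduction at C10 and no retro-aldol with a doubly stabilised leaving enolate. The silyl ether costs nothing because the key step delivers it. The forward steps must acylate the secondary allylic C10–OH beside the tertiary C5–OH and oxidise C2 last.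

**16 ⇒ 15 (C10–H).** The C10 carbinol comes from enone 15 by hydride delivery from the C5 hydroxyl, which gives the 1,3-anti diol, the relation found in the target. This is preferred to steric control because both faces of C10 are flanked (C1 methyl on one, ring A on the other). The precursor has one stereocentre less; the forward reaction must be a 1,2-reduction on the face of the C5–OH.

**15 ⇒ 12 (reconnection of O5 to C8, a bond not in the target).** Hydroxy enone 15 is the β-elimination (retro-oxa-Michael) product of bridged ketone 12. The extra bond fixes the olefin position (C1 has no hydrogen, so only C9 can be deprotonated), stores the C5 oxygen as an ether, and turns ring B into an 8-oxabicyclo[3.2.1]octan-3-one. The forward reaction must enolise toward C9 and expel the bridge oxygen from C8 without freeing a C5 alkoxide.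

**12 ⇒ 11 ⇒ 9 (the (4+3) cut: C1–C5 and C8–C9).** After re-introducing the C6=C7 double bond (11), the bicycle is cut into a 2,5-disubstituted furan and the oxyallyl unit C9–C10(O)–C1, held together by the tether C2–C3–C4. The precursor 9 is an open-chain epoxy enol silane (transient cation 10). The alternative of cutting only one of the two bonds (aldol or alkylation at C1 on a preformed ring) would make the quaternary/tertiary junction intermolecularly and stepwise. Here both rings, the C1–C5 bond and the centres C1, C5 and C8 arise together. The forward reaction needs furan face selectivity from C4, the compact approach, and anti opening of the epoxide.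

**9 ⇒ 8 ⇒ 7 ⇒ 6 ⇒ 5 (epoxide of one configuration).** 9 is the enol silane of epoxy ketone 8. The epoxide must agree with C4, which is too remote to control it, so 8 is derived from the erythro epoxy alcohol 7, made by hydroxyl-directed epoxidation of (R)-allylic alcohol 6, itself from enone 5 by catalyst-controlled reduction. The C10 carbinol is a relay that is erased by re-oxidation. Direct nucleophilic epoxidation of 5 is shorter but would give both epoxide diastereomers.

**5 ⇒ 3 + 4; 3 ⇒ 1 + 2.** The C1=C2 double bond comes from a Wittig reaction of aldehyde 3 with the α-methyl stabilised ylide 4. The C4–furan bond and the C4 stereocentre come from an enantioselective Friedel–Crafts conjugate addition of 2-methylfuran 1 to enal 2. All four building blocks are simple and achiral.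

## Roads not taken

Alternative 1: (the most obvious) cut the C8=C9 double bond and close ring B last by ring-closing metathesis of diene A1 with the second-generation Grubbs catalyst. A1 is a cyclopentanone carrying a 1-(acyloxy)allyl arm on C1 and a 3-methylbut-3-enyl arm on C5. The metathesis creates no stereocentre. C1, C5 and C10 would have to be set beforehand by separate intermolecular events: an aldol-type bond at C1 that also fixes C10, and addition of a homoallyl organometallic to a ketone flanked by a quaternary and an isopropyl-bearing carbon. None of these is relayed from another. A1 also carries the free β-hydroxy ketone through organometallic and metathesis steps. The chosen plan forms C1–C5 inside a cycloaddition and keeps the C5 oxygen as an ether until the end.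

Alternative 2: buy the ring fusion with the (R)-proline-catalysed Hajos–Parrish aldol, which gives ketol A2 with the C1 methyl, C5 hydroxyl and C2 ketone in place. Ring B would then be enlarged from six to seven members by inserting one carbon next to its ketone (diazoalkane homologation). The two α-carbons of that ketone are both CH2, so the insertion has no regiochemical bias. After it the ketone sits at C8 and still has to be turned into the methyl-bearing olefin, C10 must be oxidised, and the isopropyl group must be added at C4 on the correct face. These are three unrelated selectivity problems and roughly ten further operations. The chosen plan places C8-methyl, the C10 oxygen and C4-isopropyl in the building blocks.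

Alternative 3: cut the C1–C5 bond alone and form it by transannular aldol reaction of the ten-membered diketone A3 (enolate of the C2 ketone at C1 adding to the C5 ketone). The precursor is a stereodefined cyclodecene with a (Z)-trisubstituted double bond, and making it is at least as long as the whole present route. The aldol would have to choose C1 over C3 and the C2 over the C5 ketone for enolisation, and the configuration at C1/C5 would rest only on transannular conformational preference under equilibrating conditions. In the chosen plan the same bond is formed irreversibly, with its geometry tied to the epoxide and to C4.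

Key step: step 7

Assumption: ylide 4 is taken as purchased; where it is not stocked it is made in one operation from 3-chlorobutan-2-one and triphenylphosphine.

## Route

Step 1
Reactants: 1 2-methylfuran; 2 (E)-4-methylpent-2-enal
Product: 3 (3R)-4-methyl-3-(5-methylfuran-2-yl)pentanal
Conditions: (2R,5R)-5-benzyl-2-tert-butyl-3-methylimidazolidin-4-one (20 mol%), CF3CO2H (20 mol%), excess 1, CH2Cl2/i-PrOH, −40 °C
Reagents that add atoms: none
Why: Iminium-catalysed enantioselective Friedel–Crafts alkylation: the enal forms an (E)-iminium ion with one face shielded by the benzyl group and 2-methylfuran adds through its free 5-position to the β-carbon, setting C4; the (2R,5R) catalyst is chosen by the accepted shielding model for β-alkyl enals (the isopropyl group reverses the descriptor relative to methyl), to be confirmed on the first batch.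

Step 2
Reactants: 3 (3R)-4-methyl-3-(5-methylfuran-2-yl)pentanal; 4 3-(triphenyl-λ5-phosphanylidene)butan-2-one
Product: 5 (3E,6R)-3,7-dimethyl-6-(5-methylfuran-2-yl)oct-3-en-2-one
Conditions: toluene, 90 °C
Reagents that add atoms: none
Why: Wittig olefination with a stabilised α-branched ylide should give the (E)-trisubstituted enone; the stereocentre is β to the aldehyde and cannot epimerise.

Step 3
Reactants: 5 (3E,6R)-3,7-dimethyl-6-(5-methylfuran-2-yl)oct-3-en-2-one
Product: 6 (2R,3E,6R)-3,7-dimethyl-6-(5-methylfuran-2-yl)oct-3-en-2-ol
Conditions: (S)-2-methyl-CBS-oxazaborolidine [(S)-1-methyl-3,3-diphenyltetrahydro-1H,3H-pyrrolo[1,2-c][1,3,2]oxazaborole] (20 mol%), catecholborane, toluene, −78 °C; aq. NaOH work-up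
Reagents that add atoms: none
Why: Corey–Bakshi–Shibata reduction: the α-methylalkenyl group acts as the large and the methyl as the small substituent, so the (S) catalyst should deliver the (R)-carbinol under reagent control (C4 is too remote to interfere); catecholborane at low temperature avoids hydroboration.

Step 4
Reactants: 6 (2R,3E,6R)-3,7-dimethyl-6-(5-methylfuran-2-yl)oct-3-en-2-ol
Product: 7 (1R)-1-{(2R,3R)-2-methyl-3-[(2R)-3-methyl-2-(5-methylfuran-2-yl)butyl]oxiran-2-yl}ethan-1-ol
Conditions: VO(acac)2 (3 mol%), t-BuOOH, toluene, 0 °C
Reagents that add atoms: tert-butyl hydroperoxide, CC(C)(C)OO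
Why: Hydroxyl-directed epoxidation through the vanadate ester: allylic 1,2-strain between the olefinic methyl group and the carbinol methyl group fixes the reactive rotamer and should give the erythro epoxy alcohol, so the carbinol configuration is transcribed into both epoxide carbons; delivery is intramolecular to the allylic double bond and not to the remote furan.

Step 5
Reactants: 7 (1R)-1-{(2R,3R)-2-methyl-3-[(2R)-3-methyl-2-(5-methylfuran-2-yl)butyl]oxiran-2-yl}ethan-1-ol
Product: 8 1-{(2S,3R)-2-methyl-3-[(2R)-3-methyl-2-(5-methylfuran-2-yl)butyl]oxiran-2-yl}ethan-1-one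
Conditions: Dess–Martin periodinane [1,1,1-triacetoxy-1,1-dihydro-1,2-benziodoxol-3(1H)-one], NaHCO3, CH2Cl2, 0 °C to rt
Reagents that add atoms: none
Why: Dess–Martin oxidation under buffered, near-neutral conditions returns the ketone without touching the epoxide or the furan; the relay centre at C10 is erased and the epoxide descriptor at the former C2 of the oxirane changes only because the priorities change.

Step 6
Reactants: 8 1-{(2S,3R)-2-methyl-3-[(2R)-3-methyl-2-(5-methylfuran-2-yl)butyl]oxiran-2-yl}ethan-1-one
Product: 9 triethyl[(1-{(2S,3R)-2-methyl-3-[(2R)-3-methyl-2-(5-methylfuran-2-yl)butyl]oxiran-2-yl}ethenyl)oxy]silane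
Conditions: LiN(SiMe3)2, Et3SiCl, THF, −78 °C
Reagents that add atoms: chlorotriethylsilane, CC[Si](Cl)(CC)CC
Why: Kinetic deprotonation and O-silylation of the acetyl methyl group, the only enolisable position because the epoxide carbon next to the carbonyl is fully substituted; the epoxide is inert to the amide base at −78 °C.

Step 7
Reactants: 9 triethyl[(1-{(2S,3R)-2-methyl-3-[(2R)-3-methyl-2-(5-methylfuran-2-yl)butyl]oxiran-2-yl}ethenyl)oxy]silane
Product: 11 (1S,2R,4R,5S,8R)-5,8-epoxy-2-(triethylsilyloxy)dauc-6-en-10-one, via silyloxyallyl cation 10 (not isolated)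
Conditions: Et3SiOTf (10 mol%), CH2Cl2, −78 °C; Et3N quench
Reagents that add atoms: none
Why: Et3SiOTf silylates the epoxide oxygen and the tertiary C1–O bond, allylic to the enol silane, opens to the 2-silyloxyallyl cation 10 (or is displaced in an asynchronous SN2-like event); the tethered furan adds across C1 and C9, and loss of the silyl cation from the carbonyl oxygen of the adduct returns the catalyst, so the silyl group ends on the C2 oxygen. The closest known reaction type is the silyl-triflate-catalysed intramolecular (4+3) cycloaddition of epoxy enol silanes with tethered furans, a member of the furan/oxyallyl cation cycloaddition family. Ring B closes in the (4+3) mode (bonds C1–C5 and C9–C8 to the 5- and 2-positions of the furan, giving the 8-oxabicyclo[3.2.1]octenone), and ring A closes in the same event through the three-atom tether C2–C3–C4, the C1–C5 bond being a 5-exo attack of the furan on the allyl terminus. C5 and C8: the furan face is set by C4, whose isopropyl group turns toward the furan oxygen to avoid allylic 1,3-strain with H–C6, which places isopropyl and the bridge oxygen cis on ring A. C1: the furan enters anti to the departing epoxide oxygen (anti to the C2 silyloxy group), and the compact arrangement (C10 over the furan carbons, tether on the oxygen side of the allyl unit) puts the C1 methyl on the side of the bridge oxygen, which is the cis ring fusion; the extended arrangement would press that methyl onto H–C6. C2 is carried over unchanged from the epoxide. The step needs the C4 centre and the epoxide to ask for the same furan face, which the reagent-controlled steps 3 and 4 secure, and it needs the compact over the extended approach, which the methyl/H–C6 repulsion is expected to favour. It also needs ring closure to outrun a 1,2-hydride shift from C2 to the cationic C1, which the five-membered tether and the low temperature should ensure.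

Step 8
Reactants: 11 (1S,2R,4R,5S,8R)-5,8-epoxy-2-(triethylsilyloxy)dauc-6-en-10-one
Product: 12 (1S,2R,4R,5S,8S)-5,8-epoxy-2-(triethylsilyloxy)daucan-10-one
Conditions: H2 (1 atm), Pd/C, EtOAc, rt
Reagents that add atoms: none
Why: Catalytic hydrogenation of the strained bridged cis-disubstituted double bond, the only C=C in the molecule; no stereocentre is created (the C8 descriptor changes only through priorities) and the ketone and silyl ether are untouched in ethyl acetate.

Step 9
Reactants: 12 (1S,2R,4R,5S,8S)-5,8-epoxy-2-(triethylsilyloxy)daucan-10-one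
Product: 15 (1S,2R,4R,5S)-5-hydroxy-2-(triethylsilyloxy)dauc-8-en-10-one, via trimethylsilyl enol ether 13 (not isolated), via ring-opened trimethylsilyl ether 14 (not isolated)
Conditions: Me3SiOTf, Et3N, CH2Cl2, 0 °C to rt; then citric acid, MeOH, 0 °C
Reagents that add atoms: none
Why: Silyl-triflate-mediated β-elimination of an 8-oxabicyclo[3.2.1]octan-3-one: soft enolisation can only go toward C9 (C1 has no hydrogen), and the enol ether expels the silyl-activated bridge oxygen from C8, giving the C8=C9 enone with the C5 oxygen trapped as a silyl ether so that no free alkoxide (retro-aldol) appears; mild acidic methanolysis then removes the tertiary trimethylsilyl ether and should leave the hindered secondary triethylsilyl ether.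

Step 10
Reactants: 15 (1S,2R,4R,5S)-5-hydroxy-2-(triethylsilyloxy)dauc-8-en-10-one
Product: 16 (1S,2R,4R,5S,10R)-2-(triethylsilyloxy)dauc-8-ene-5,10-diol
Conditions: Me4NBH(OAc)3, MeCN/AcOH, −30 °C
Reagents that add atoms: none
Why: Hydroxyl-directed triacetoxyborohydride reduction (1,3-anti selective): the C5 hydroxyl exchanges onto boron and delivers hydride to the C10 carbonyl carbon on its own face, so the new hydroxyl should end trans to the C5 hydroxyl and to the C1 methyl; the reagent reduces in the 1,2 mode and there is no other carbonyl.

Step 11
Reactants: 16 (1S,2R,4R,5S,10R)-2-(triethylsilyloxy)dauc-8-ene-5,10-diol; 17 4-methoxybenzoyl chloride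
Product: 18 (1S,2R,4R,5S,10R)-5-hydroxy-2-(triethylsilyloxy)dauc-8-en-10-yl 4-methoxybenzoate
Conditions: pyridine, DMAP, CH2Cl2, 0 °C to 40 °C
Reagents that add atoms: none
Why: DMAP-catalysed acylation: only the secondary allylic C10 hydroxyl is acylated, the tertiary C5 hydroxyl being inert under these conditions; the configuration at C10 is retained.

Step 12
Reactants: 18 (1S,2R,4R,5S,10R)-5-hydroxy-2-(triethylsilyloxy)dauc-8-en-10-yl 4-methoxybenzoate
Product: 19 (1R,2R,4R,5S,10R)-2,5-dihydroxydauc-8-en-10-yl 4-methoxybenzoate
Conditions: HF·pyridine, pyridine, THF, 0 °C to rt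
Reagents that add atoms: none
Why: Fluoride-mediated desilylation in a buffered acidic medium, chosen over basic fluoride to avoid 1,3-acyl migration from O10 to O2 and retro-aldol chemistry; the C1 descriptor changes only through priorities.

Step 13
Reactants: 19 (1R,2R,4R,5S,10R)-2,5-dihydroxydauc-8-en-10-yl 4-methoxybenzoate
Product: 20 (1R,4R,5S,10R)-5-hydroxy-2-oxodauc-8-en-10-yl 4-methoxybenzoate (target)
Conditions: Dess–Martin periodinane, NaHCO3, CH2Cl2, rt
Reagents that add atoms: none
Why: Dess–Martin oxidation of the hindered secondary C2 alcohol under near-neutral conditions; the tertiary alcohol, the allylic ester and the double bond are inert, and the β-hydroxy ketone is formed only in this last step.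

## Compound list

1 | 2-methylfuran | Cc1ccco1 | starting material
2 | (E)-4-methylpent-2-enal | CC(C)/C=C/C=O | starting material
3 | (3R)-4-methyl-3-(5-methylfuran-2-yl)pentanal | O=CC[C@H](C(C)C)c1ccc(C)o1 | intermediate
4 | 3-(triphenyl-λ5-phosphanylidene)butan-2-one | CC(=O)C(C)=P(c1ccccc1)(c1ccccc1)c1ccccc1 | starting material
5 | (3E,6R)-3,7-dimethyl-6-(5-methylfuran-2-yl)oct-3-en-2-one | CC(=O)/C(C)=C/C[C@H](C(C)C)c1ccc(C)o1 | intermediate
6 | (2R,3E,6R)-3,7-dimethyl-6-(5-methylfuran-2-yl)oct-3-en-2-ol | C[C@@H](O)/C(C)=C/C[C@H](C(C)C)c1ccc(C)o1 | intermediate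
7 | (1R)-1-{(2R,3R)-2-methyl-3-[(2R)-3-methyl-2-(5-methylfuran-2-yl)butyl]oxiran-2-yl}ethan-1-ol | C[C@@H](O)[C@@]1(C)O[C@@H]1C[C@H](C(C)C)c2ccc(C)o2 | intermediate
8 | 1-{(2S,3R)-2-methyl-3-[(2R)-3-methyl-2-(5-methylfuran-2-yl)butyl]oxiran-2-yl}ethan-1-one | CC(=O)[C@@]1(C)O[C@@H]1C[C@H](C(C)C)c2ccc(C)o2 | intermediate
9 | triethyl[(1-{(2S,3R)-2-methyl-3-[(2R)-3-methyl-2-(5-methylfuran-2-yl)butyl]oxiran-2-yl}ethenyl)oxy]silane | C=C(O[Si](CC)(CC)CC)[C@@]1(C)O[C@@H]1C[C@H](C(C)C)c2ccc(C)o2 | intermediate
10 | (4R,6R)-3,7-dimethyl-6-(5-methylfuran-2-yl)-2,4-bis(triethylsilyloxy)oct-1-en-3-ylium trifluoromethanesulfonate (silyloxyallyl cation) | C=C(O[Si](CC)(CC)CC)[C+](C)[C@H](O[Si](CC)(CC)CC)C[C@H](C(C)C)c1ccc(C)o1.[O-]S(=O)(=O)C(F)(F)F | intermediate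
11 | (1S,2R,4R,5S,8R)-5,8-epoxy-2-(triethylsilyloxy)dauc-6-en-10-one (oxygen bridge C5–O–C8 on the face of the C1 methyl) | O=C1C[C@]3(C)C=C[C@]2(O3)[C@@H](C(C)C)C[C@@H](O[Si](CC)(CC)CC)[C@]12C | intermediate
12 | (1S,2R,4R,5S,8S)-5,8-epoxy-2-(triethylsilyloxy)daucan-10-one | O=C1C[C@]3(C)CC[C@]2(O3)[C@@H](C(C)C)C[C@@H](O[Si](CC)(CC)CC)[C@]12C | intermediate
13 | (1S,2R,4R,5S,8S)-5,8-epoxy-2-(triethylsilyloxy)-10-(trimethylsilyloxy)dauc-9-ene | C[Si](C)(C)OC1=C[C@]3(C)CC[C@]2(O3)[C@@H](C(C)C)C[C@@H](O[Si](CC)(CC)CC)[C@]12C | intermediate
14 | (1S,2R,4R,5S)-2-(triethylsilyloxy)-5-(trimethylsilyloxy)dauc-8-en-10-one | O=C1C=C(C)CC[C@]2(O[Si](C)(C)C)[C@@H](C(C)C)C[C@@H](O[Si](CC)(CC)CC)[C@]12C | intermediate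
15 | (1S,2R,4R,5S)-5-hydroxy-2-(triethylsilyloxy)dauc-8-en-10-one | O=C1C=C(C)CC[C@]2(O)[C@@H](C(C)C)C[C@@H](O[Si](CC)(CC)CC)[C@]12C | intermediate
16 | (1S,2R,4R,5S,10R)-2-(triethylsilyloxy)dauc-8-ene-5,10-diol | O[C@@H]1C=C(C)CC[C@]2(O)[C@@H](C(C)C)C[C@@H](O[Si](CC)(CC)CC)[C@]12C | intermediate
17 | 4-methoxybenzoyl chloride | COc1ccc(C(Cl)=O)cc1 | starting material
18 | (1S,2R,4R,5S,10R)-5-hydroxy-2-(triethylsilyloxy)dauc-8-en-10-yl 4-methoxybenzoate | COc1ccc(C(=O)O[C@@H]2C=C(C)CC[C@]3(O)[C@@H](C(C)C)C[C@@H](O[Si](CC)(CC)CC)[C@]23C)cc1 | intermediate
19 | (1R,2R,4R,5S,10R)-2,5-dihydroxydauc-8-en-10-yl 4-methoxybenzoate | COc1ccc(C(=O)O[C@@H]2C=C(C)CC[C@]3(O)[C@@H](C(C)C)C[C@@H](O)[C@]23C)cc1 | intermediate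
20 | (1R,4R,5S,10R)-5-hydroxy-2-oxodauc-8-en-10-yl 4-methoxybenzoate | COc1ccc(C(=O)O[C@@H]2C=C(C)CC[C@]3(O)[C@@H](C(C)C)CC(=O)[C@]23C)cc1 | target

## Step count and risks

Total step count: 13. Longest linear sequence: 13 steps (1 and 2 to 20).

**Step 7 (key step).** Most likely failure: approach through the extended instead of the compact arrangement, which would put the C1 methyl anti to the oxygen bridge (trans ring fusion). Diversion of the silyl-bound cation by a 1,2-hydride shift from C2, or by Friedel–Crafts attack at the furan β-position, is also possible. Both stem from the high electrophilicity of a Lewis-acid-bound tertiary oxyallyl cation. The fallback generates the oxyallyl species from the other terminus and without a Lewis acid; it sets out from 8 and returns at 11. Reductive opening of the epoxide of 8 at the carbonyl-bearing carbon with SmI2 (THF/MeOH, −90 °C) should give the β-hydroxy ketone F1, with the C2 carbinol retained and C1 now a CH of no consequence. Silylation (Et3SiCl, imidazole) gives the triethylsilyl ether F2. Kinetic enolate formation at the methyl group (LiN(i-Pr)2, −78 °C) and chlorination with p-toluenesulfonyl chloride gives the chloromethyl ketone F3. NaOCH2CF3 in CF3CH2OH then enolises F3 toward C1 and ionises the C9–Cl bond, and the metal-free oxyallyl intermediate, less electrophilic and more prone to a concerted compact cycloaddition, closes to 11.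

**Step 9.** Most likely failure: slow ring opening, because the bridgehead C8–O bond overlaps poorly with the enol π-system in the bicyclic chair. Forcing it risks loss of the triethylsilyl ether or ionisation at C8 without regiocontrol. The fallback makes the C9 enolate reductively on an oxophilic metal; it sets out from 12 and returns at 15. LiN(SiMe3)2/Me3SiCl gives enol ether 13, N-bromosuccinimide converts it into the 9-bromo ketone F4 (no furan is left to compete), and SmI2 (THF, −78 °C) produces the samarium enolate, whose trivalent samarium ion can bind the bridge oxygen and assist its departure from C8. Aqueous work-up gives 15.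

**Step 1.** Most likely failure: low rate and eroded enantioselectivity with the β-branched enal, and acid-induced oligomerisation of the furan. The fallback uses auxiliary control; it sets out from 1 and returns at 3. Vilsmeier–Haack formylation of 1 gives 5-methylfuran-2-carbaldehyde F5 (also purchasable). Knoevenagel–Doebner condensation with malonic acid gives the acrylic acid F6. Mixed-anhydride coupling with lithiated (4S)-4-phenyl-1,3-oxazolidin-2-one gives imide F7 (auxiliary enantiomer assigned by the chelate model). Conjugate addition of i-PrMgCl/CuBr·SMe2 anti to the phenyl group gives adduct F8. LiBH4 releases the auxiliary and gives alcohol F9, and Dess–Martin oxidation gives 3.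

**Step 4.** Most likely failure: oxidation of the electron-rich 2,5-dialkylfuran by the metal peroxide in competition with the directed epoxidation, or erosion of the erythro preference. The fallback moves stereocontrol to a tartrate ligand at low temperature and no longer needs step 3; it sets out from 3 and returns at 8. Wittig reaction of 3 with ethyl 2-(triphenylphosphoranylidene)propanoate gives the (E)-enoate F10, and i-Bu2AlH reduction gives the primary allylic alcohol F11. Sharpless asymmetric epoxidation (Ti(OiPr)4, D-(−)-diethyl tartrate, t-BuOOH, −20 °C) gives the epoxy alcohol F12. Dess–Martin oxidation gives the epoxy aldehyde F13, MeMgBr gives the carbinol F14 as a mixture of carbinol epimers, and Dess–Martin oxidation converges on 8.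

**Step 10.** Most likely failure: slow exchange of the tertiary hydroxyl onto boron, so that undirected hydride delivery to the other face or conjugate reduction takes over. The fallback sets C10 by inversion during ester formation; it sets out from 15 and returns at 18. Luche reduction (NaBH4, CeCl3·7H2O, MeOH, −78 °C) under steric control gives, if the face is the opposite one, the 10-epimeric diol F15. Mitsunobu esterification of F15 with 4-methoxybenzoic acid (PPh3, diisopropyl azodicarboxylate) inverts C10 and installs the ester in one operation to give 18. Any 16 formed in the Luche reduction is simply acylated as in step 11.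

## Further compounds

F1 | step 7 | (4R,6R)-4-hydroxy-3,7-dimethyl-6-(5-methylfuran-2-yl)octan-2-one (both C3 epimers) | CC(=O)C(C)[C@H](O)C[C@H](C(C)C)c1ccc(C)o1
F2 | step 7 | (4R,6R)-3,7-dimethyl-6-(5-methylfuran-2-yl)-4-(triethylsilyloxy)octan-2-one (both C3 epimers) | CC(=O)C(C)[C@H](O[Si](CC)(CC)CC)C[C@H](C(C)C)c1ccc(C)o1
F3 | step 7 | (4R,6R)-1-chloro-3,7-dimethyl-6-(5-methylfuran-2-yl)-4-(triethylsilyloxy)octan-2-one (both C3 epimers) | ClCC(=O)C(C)[C@H](O[Si](CC)(CC)CC)C[C@H](C(C)C)c1ccc(C)o1
F4 | step 9 | (1S,2R,4R,5S,8S)-9-bromo-5,8-epoxy-2-(triethylsilyloxy)daucan-10-one (both C9 epimers) | O=C1C(Br)[C@]3(C)CC[C@]2(O3)[C@@H](C(C)C)C[C@@H](O[Si](CC)(CC)CC)[C@]12C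
F5 | step 1 | 5-methylfuran-2-carbaldehyde | Cc1ccc(C=O)o1
F6 | step 1 | (2E)-3-(5-methylfuran-2-yl)prop-2-enoic acid | Cc1ccc(/C=C/C(=O)O)o1
F7 | step 1 | (4S)-3-[(2E)-3-(5-methylfuran-2-yl)prop-2-enoyl]-4-phenyl-1,3-oxazolidin-2-one | Cc1ccc(/C=C/C(=O)N2[C@@H](c3ccccc3)COC2=O)o1
F8 | step 1 | (4S)-3-[(3R)-4-methyl-3-(5-methylfuran-2-yl)pentanoyl]-4-phenyl-1,3-oxazolidin-2-one | Cc1ccc([C@@H](C(C)C)CC(=O)N2[C@@H](c3ccccc3)COC2=O)o1
F9 | step 1 | (3R)-4-methyl-3-(5-methylfuran-2-yl)pentan-1-ol | OCC[C@H](C(C)C)c1ccc(C)o1
F10 | step 4 | ethyl (2E,5R)-2,6-dimethyl-5-(5-methylfuran-2-yl)hept-2-enoate | CCOC(=O)/C(C)=C/C[C@H](C(C)C)c1ccc(C)o1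
F11 | step 4 | (2E,5R)-2,6-dimethyl-5-(5-methylfuran-2-yl)hept-2-en-1-ol | OC/C(C)=C/C[C@H](C(C)C)c1ccc(C)o1
F12 | step 4 | {(2R,3R)-2-methyl-3-[(2R)-3-methyl-2-(5-methylfuran-2-yl)butyl]oxiran-2-yl}methanol | OC[C@@]1(C)O[C@@H]1C[C@H](C(C)C)c2ccc(C)o2
F13 | step 4 | (2S,3R)-2-methyl-3-[(2R)-3-methyl-2-(5-methylfuran-2-yl)butyl]oxirane-2-carbaldehyde | O=C[C@@]1(C)O[C@@H]1C[C@H](C(C)C)c2ccc(C)o2
F14 | step 4 | 1-{(2R,3R)-2-methyl-3-[(2R)-3-methyl-2-(5-methylfuran-2-yl)butyl]oxiran-2-yl}ethan-1-ol (both carbinol epimers) | CC(O)[C@@]1(C)O[C@@H]1C[C@H](C(C)C)c2ccc(C)o2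
F15 | step 10 | (1S,2R,4R,5S,10S)-2-(triethylsilyloxy)dauc-8-ene-5,10-diol | O[C@H]1C=C(C)CC[C@]2(O)[C@@H](C(C)C)C[C@@H](O[Si](CC)(CC)CC)[C@]12C
A1 | alternative 1 | ring-closing-metathesis diene: 2-methylcyclopentanone with the 1-(4-methoxybenzoyloxy)prop-2-enyl group on C1, hydroxyl and 3-methylbut-3-enyl on C5, isopropyl on C4, configured as in the target | COc1ccc(C(=O)O[C@H](C=C)[C@@]2(C)C(=O)C[C@H](C(C)C)[C@@]2(O)CCC(C)=C)cc1
A2 | alternative 2 | (3aR,7aR)-3a-hydroxy-7a-methylhexahydro-1H-indene-1,5(4H)-dione (Hajos–Parrish ketol of the (R)-proline series) | C1CC(=O)C[C@]2(O)CCC(=O)[C@]12C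
A3 | alternative 3 | (Z)-cyclodecenedione: 4-isopropyl-1,8-dimethyl-2,5-dioxocyclodec-8-en-10-yl 4-methoxybenzoate, (4R,10R), C1 epimerisable | COc1ccc(C(=O)O[C@@H]2/C=C(C)\CCC(=O)[C@@H](C(C)C)CC(=O)C2C)cc1
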